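The numbers in the tables stem from a simulated flask with constants of no real substance, noise included.

You cannot draw an excess of right-handed substrate from a racemate without spending substrate: it appears as the left-handed substrate falls lower, as in the east run at 25.0 min, 26.9 % against 36.6 %.

common to all: gas 7.8 mM (held)
- east: left-handed substrate 0.050 M; right-handed substrate 0.050 M; catalyst 1 mM; run made earlier
- west: left-handed substrate 0.075 M; right-handed substrate 0.075 M; catalyst 1 mM; run made earlier
- flask: left-handed substrate 0.10 M; right-handed substrate 0.10 M; catalyst 1.0 mM; time 40 min

| run | time / min | right-handed substrate / % | left-handed substrate / % |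
|---|---|---|---|
| east | 2.00 | 48.1 | 49.1 |
| east | 4.00 | 49.4 | 47.3 |
| east | 10.0 | 45.6 | 40.3 |
| east | 25.0 | 36.6 | 26.9 |
| west | 2.00 | 50.5 | 48.3 |
| west | 4.00 | 48.3 | 46.3 |
| west | 10.0 | 45.7 | 41.4 |
| west | 25.0 | 38.4 | 31.7 |

(scatter of a reading: 1 percentage point)

- catalyst is single-handed; left-handed substrate and right-handed substrate are mirror images of each other, charged as a racemate, each of them at the stated concentration
- at the start none of the gas is in solution

* whether the excess of right-handed substrate over left-handed substrate among what is left of the two reaches 95 % by 40 min (no / yes)
* the highest excess of right-handed substrate over left-handed substrate among what is left of the two up to 40 min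

Start with the end state. Take each substrate's remains as a fraction of its own charge, and call the logarithm of the left-handed remains over the logarithm of the right-handed remains the selectivity factor. Pooling the last readings of both runs, I read it as 1.87. The ratio of left-handed to right-handed remains is then the right-handed remains raised to the factor minus one, and the excess is one minus that ratio over one plus it. An excess of 95 % therefore needs the right-handed remains at 1.47 %, so nearly all of that substrate must go.

Now the clocks, fastest first. The gas starts out of solution, and the east run reads 2.80 % lost by 2.00 min, so I count the start-up as about 4.00 min, short beside 40 min, and leave it out of the reckoning. Between the last two readings, consumption reads 1.49 mM min⁻¹ in the east run and 1.70 mM min⁻¹ in the west run, a rise by a factor of 1.14 for a charge larger by a factor of 1.50. At the west pace the flask's charge would take 118 min to clear, longer than the 40 min allowed. So I reckon that the flask keeps 66.0 % of its charge and spends about a third. Split by the factor, that is 74.8 % right-handed remains, and my excess at the end is 12.6 %. Those remains stand above the 1.47 % required, so I answer no.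

The forecast says no and 12 %, within 8 % to 17 %, reasoning that “The catalyst is therefore close to saturation”.

The flask gives no, with a top of 17.4 %.

    partner + catalyst + left-handed substrate → catalyst + left-handed product (k = 8300 M⁻² min⁻¹)
    partner + catalyst + right-handed substrate → catalyst + right-handed product (k = 3900 M⁻² min⁻¹)
    gas ⇌ partner, rate k3*(csat - [partner]) (kL = 0.350 min⁻¹)
    catalyst ⇌ dormant form (K = 1.40, k = 0.00240 min⁻¹)
    partner → decomposed reagent (k = 0.0200 min⁻¹)

Put 1.87 on the flask's right-handed remains of 73 % and the excess comes to 13.5 %, against the 17.4 % it shows. Its remains of 51 % and 73 % give a factor of 2.13. Now read the same flask at 2.5 h: the left-handed remains are 1.7 % and the right-handed 15 %, again a factor of 2.15. That factor on 15 % gives 79.0 %, and the excess in that flask tops out at 79.1 %.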